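**Assumptions.** 3-Hydroxy-3-methylglutaric (HMG) anhydride 13 is bought as a catalogue compound. L-DIPT (step 9) and quinidine (step 11) are taken to give the required sense; I could not assign either from a firm model, so each is checked on a small model run, with D-DIPT and quinine as the mirror-image switches.

**Locants.** Drimane numbering for the decalin (C11 is the CH2 linking to the ring). In the six-membered ring, C1' bears C11, C2' is the epoxide CH, C3' is the C=O next to C2', C4' bears C7' (CH2O), C5' is =CH, and C6' is the C=O next to C1'.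

## Retrosynthetic overview

1. Target ⇒ 4'-oxomacrophorin A + prochiral HMG anhydride; a desymmetrising alcoholysis sets the HMG centre (3S) and leaves the free acid.
2. Epoxyquinone ⇒ quinone monoketal by a C7'-hydroxyl-directed, tartrate-controlled nucleophilic epoxidation, which sets C1' and C2' together.
3. Quinone monoketal ⇒ a plain, para-unsubstituted phenol by a double oxidative dearomatisation that installs the para oxygen during the dearomatisation (key step).
4. Phenol ⇒ Ni cross-electrophile coupling of a C11 iodide (from sclareolide by lactol β-fragmentation) with methyl 4-bromo-3-hydroxybenzoate; the 8α-oxygen is later eliminated to the 8(12)-alkene.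
5. Rings: the trans-decalin is bought (sclareolide), the carbocycle is the benzoate ring, and the oxirane is the only ring made, formed last (step 9).

## Route

**Step 1**
Reactants: 1, (+)-sclareolide (8α,12-olide; 5α-H, 9α-H, 8β-Me, 10β-Me)
Product: 2, sclareolide lactol (12-hydroxy-8α,12-epoxy-homodrimane, anomer mixture)
Conditions: DIBAL-H (1.1 equiv), CH2Cl2, −78 °C
Reagents that add atoms: none
Why: Partial hydride reduction of a γ-lactone stops at the lactol at −78 °C and touches no stereocentre.

**Step 2**
Reactants: 2, sclareolide lactol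
Product: 3, 11-iodo-drimane-8α-yl formate
Conditions: PhI(OAc)2, I2, hν (W lamp), cyclohexane/CH2Cl2, rt
Reagents that add atoms: iodine, II
Why: Suárez hypoiodite reaction: the lactol alkoxy radical undergoes β-scission of C11–C12, C12 stays on the 8α-oxygen as a formate and the primary C11 radical is trapped by iodine, with C8 and C9 untouched.

**Step 3**
Reactants: 4, methyl 4-bromo-3-hydroxybenzoate
Product: 5, methyl 4-bromo-3-(pivaloyloxy)benzoate
Conditions: PivCl, Et3N, DMAP (cat.), CH2Cl2, 0 °C to rt
Reagents that add atoms: pivaloyl chloride, CC(C)(C)C(=O)Cl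
Why: Simple phenol acylation; the pivalate masks the phenol through steps 4–6 and is removed for free in the step-7 hydride reduction.

**Step 4**
Reactants: 3, 11-iodo-drimane-8α-yl formate; 5, methyl 4-bromo-3-(pivaloyloxy)benzoate (1.5 equiv)
Product: 6, methyl 4-(8α-formyloxydriman-11-yl)-3-(pivaloyloxy)benzoate
Conditions: NiI2·xH2O (10 mol%), 1,10-phenanthroline (10 mol%), Zn (2 equiv), NaI (25 mol%), pyridine (10 mol%), DMPU, 60 °C
Reagents that add atoms: none (both partners are numbered reactants)
Why: Weix-type Ni-catalysed reductive cross-electrophile coupling: the hindered primary iodide reacts as a C11 radical captured by Ar–Ni(II), so SN2 hindrance is irrelevant, the esters and formate are tolerated, and no stereocentre is involved.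

**Step 5**
Reactants: 6
Product: 7, methyl 4-(8α-hydroxydriman-11-yl)-3-(pivaloyloxy)benzoate
Conditions: K2CO3 (0.2 equiv), MeOH/THF, 0 °C, stopped at full formate consumption
Reagents that add atoms: none
Why: Chemoselective transesterification: a formate is far more labile than an aryl pivalate or methyl benzoate, so only the tertiary 8α-OH is released.

**Step 6**
Reactants: 7
Product: 8, methyl 4-(drim-8(12)-en-11-yl)-3-(pivaloyloxy)benzoate (5S,9S,10S)
Conditions: SOCl2 (3 equiv), pyridine, CH2Cl2, −78 °C; AgNO3–SiO2 chromatography
Reagents that add atoms: none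
Why: Chlorosulfite E2 dehydration: the equatorial 8α leaving group has no anti-periplanar ring hydrogen, so the C12 methyl hydrogens are removed preferentially and the exocyclic alkene is the main product (minor Δ7/Δ8 isomers are separated); C9 is untouched.

**Step 7**
Reactants: 8
Product: 9, 5-(hydroxymethyl)-2-(drim-8(12)-en-11-yl)phenol
Conditions: LiAlH4 (4 equiv), THF, 0 °C to rt; Rochelle-salt work-up (no acid)
Reagents that add atoms: none
Why: Hydride reduction converts the methyl ester to CH2OH and cleaves the aryl pivalate in the same flask; the isolated alkene is inert and the neutral work-up avoids phenol-to-C8 chroman cyclisation.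

**Step 8 (key step)**
Reactants: 9
Product: 10, 4,4-dimethoxy-5-(hydroxymethyl)-2-(drim-8(12)-en-11-yl)cyclohexa-2,5-dien-1-one (ketal at C3', C=O at C6')
Conditions: PhI(OAc)2 (2.3 equiv), NaHCO3, MeOH (dilute), 0 °C
Reagents that add atoms: methanol, CO (both OMe groups)
Why: Double hypervalent-iodine oxidative dearomatisation (Pelter/Kita type): MeOH attacks the aryl-λ3-iodane at the free para carbon C3' to give the p-methoxyphenol, which is more electron-rich and is oxidised again in situ to the dimethyl monoketal; the C7' hydroxyl cannot reach C3', solvent MeOH outcompetes the remote alkene, and no stereocentre is formed.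

**Step 9**
Reactants: 10
Product: 11, (1'R,2'S)-1',2'-epoxide of 10, i.e. (1R,6S)-5,5-dimethoxy-4-(hydroxymethyl)-1-(drim-8(12)-en-11-yl)-7-oxabicyclo[4.1.0]hept-3-en-2-one
Conditions: Ph3COOH (1.5 equiv), NaHMDS, L-(+)-DIPT, 4 Å MS, PhMe, −60 to −40 °C
Reagents that add atoms: trityl hydroperoxide, OOC(c1ccccc1)(c1ccccc1)c1ccccc1 (one O)
Why: Porco tartrate-mediated, hydroxyl-directed Weitz–Scheffer epoxidation: the C7' sodium alkoxide anchors the chiral tartrate–peroxide aggregate and delivers the peroxide across the ketal carbon to C2' (the only unsubstituted β-carbon, C4' being blocked), and the enolate closes on O–O, so C1' and C2' are set together as a cis-epoxide under reagent control.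

**Step 10**
Reactants: 11
Product: 12, 4'-oxomacrophorin A, (1R,6S)-4-(hydroxymethyl)-1-(drim-8(12)-en-11-yl)-7-oxabicyclo[4.1.0]hept-3-ene-2,5-dione
Conditions: montmorillonite K10, wet CH2Cl2, rt
Reagents that add atoms: water, O
Why: Mild heterogeneous acid hydrolysis of the dimethyl ketal via an allylically stabilised oxocarbenium ion; the electron-poor α,β-epoxy ketone and the exocyclic alkene survive these conditions and no stereocentre is touched.

**Step 11**
Reactants: 12, 4'-oxomacrophorin A; 13, 3-hydroxy-3-methylglutaric anhydride (2 equiv)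
Product: 14, 4'-oxomacrophorin D (target; 5S,9S,10S,1'R,2'S, HMG 3S)
Conditions: quinidine (2.2 equiv), PhMe/THF 4:1, −45 °C, 48 h; then cold 0.5 M citric acid wash
Reagents that add atoms: none (13 is a numbered reactant)
Why: Proposed new method: cinchona-alkaloid general-base alcoholysis of the prochiral anhydride with the complex primary alcohol as limiting reagent — the quinuclidine nitrogen activates the C7' hydroxyl and the alkaloid pocket, helped by hydrogen bonding to the anhydride 3-OH, exposes one enantiotopic carbonyl, giving the (3S)-hemiester and the free acid in one operation with no HMG protecting groups; the closest known reactions are Bolm/Deng desymmetrising alcoholysis of 3-substituted glutaric anhydrides and the non-selective pyridine-mediated HMG-anhydride acylation of alcohols.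

## Compound list

1 | (+)-sclareolide | C[C@@]12CC[C@H]3C(C)(C)CCC[C@]3(C)[C@H]1CC(=O)O2 | starting material
2 | sclareolide lactol (anomer mixture) | C[C@@]12CC[C@H]3C(C)(C)CCC[C@]3(C)[C@H]1CC(O)O2 | intermediate
3 | 11-iodo-drimane-8α-yl formate | O=CO[C@]1(C)CC[C@H]2C(C)(C)CCC[C@]2(C)[C@H]1CI | intermediate
4 | methyl 4-bromo-3-hydroxybenzoate | COC(=O)c1ccc(Br)c(O)c1 | starting material
5 | methyl 4-bromo-3-(pivaloyloxy)benzoate | COC(=O)c1ccc(Br)c(OC(=O)C(C)(C)C)c1 | intermediate
6 | methyl 4-(8α-formyloxydriman-11-yl)-3-(pivaloyloxy)benzoate | O=CO[C@]1(C)CC[C@H]2C(C)(C)CCC[C@]2(C)[C@H]1Cc1ccc(C(=O)OC)cc1OC(=O)C(C)(C)C | intermediate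
7 | methyl 4-(8α-hydroxydriman-11-yl)-3-(pivaloyloxy)benzoate | O[C@]1(C)CC[C@H]2C(C)(C)CCC[C@]2(C)[C@H]1Cc1ccc(C(=O)OC)cc1OC(=O)C(C)(C)C | intermediate
8 | methyl 4-(drim-8(12)-en-11-yl)-3-(pivaloyloxy)benzoate | C=C1CC[C@H]2C(C)(C)CCC[C@]2(C)[C@H]1Cc1ccc(C(=O)OC)cc1OC(=O)C(C)(C)C | intermediate
9 | 5-(hydroxymethyl)-2-(drim-8(12)-en-11-yl)phenol | C=C1CC[C@H]2C(C)(C)CCC[C@]2(C)[C@H]1Cc1ccc(CO)cc1O | intermediate
10 | 4,4-dimethoxy-5-(hydroxymethyl)-2-(drim-8(12)-en-11-yl)cyclohexa-2,5-dien-1-one | C=C1CC[C@H]2C(C)(C)CCC[C@]2(C)[C@H]1CC1=CC(OC)(OC)C(CO)=CC1=O | intermediate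
11 | (1'R,2'S)-epoxy quinone monoketal | C=C1CC[C@H]2C(C)(C)CCC[C@]2(C)[C@H]1C[C@@]12O[C@@H]1C(OC)(OC)C(CO)=CC2=O | intermediate
12 | 4'-oxomacrophorin A | C=C1CC[C@H]2C(C)(C)CCC[C@]2(C)[C@H]1C[C@@]12O[C@@H]1C(=O)C(CO)=CC2=O | intermediate
13 | 3-hydroxy-3-methylglutaric anhydride | CC1(O)CC(=O)OC(=O)C1 | starting material
14 | 4'-oxomacrophorin D | C=C1CC[C@H]2C(C)(C)CCC[C@]2(C)[C@H]1C[C@@]12O[C@@H]1C(=O)C(COC(=O)C[C@@](C)(O)CC(=O)O)=CC2=O | target

## Totals and risks

Total steps: 11. Longest linear sequence: 10 (steps 1, 2, 4–11 from sclareolide).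

Three steps most likely to fail:

- **Step 11 (desymmetrising acylation).** The Me/OH difference at C3 of the anhydride is small, so the 3S:3R ratio may be modest and the epimers are hard to separate. Fallback: esterify 12 (Yamaguchi) with an enantiopure, carboxyl-masked HMG half-ester (allyl ester, made by desymmetrisation on the simple diester or anhydride where ee can be measured and upgraded), then remove the allyl group with Pd(0).
- **Step 4 (cross-electrophile coupling).** A β,β-disubstituted primary iodide with an ortho-substituted aryl bromide is demanding, and the C11 radical could abstract the formyl hydrogen. Fallback: a polar union — aryllithium from bis-silylated 4-bromo-3-hydroxybenzyl alcohol added to drim-8(12)-en-11-al, followed by Barton–McCombie removal of the benzylic hydroxyl.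
- **Step 8 (double dearomatisation).** Ortho attack, or alkene capture of the oxidised phenol, may compete with para attack. Fallback: carry the para oxygen from the start by coupling 3 with methyl 4-bromo-2-methoxy-5-(pivaloyloxy)benzoate (from a 2,5-dihydroxybenzoate), so the dearomatisation becomes a single oxidation of a p-methoxyphenol to the same monoketal 10.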